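**Plan**
Target: (6R)-ε,ψ-carotene (δ-carotene). Carotenoid numbering is used: ε ring C1–C6, chain C7–C15 then C15'–C1', methyls C16–C20 and C16'–C20'.
Cuts: first the sp2–sp2 bond C14–C15 together with C13–C20 (methyl), which gives C18 tetraenyne 22, Me3Al and C21 bromoheptaene 16. The same double cut follows at C10–C11/C9–C19, C14'–C15'/C13'–C20', C10'–C11'/C9'–C19' and C6'–C7'/C5'–C18'.
Enabling feature: each chain methyl sits on an E-trisubstituted alkene (C20–C13=C14 at the union) whose CH end is bonded to an unbranched E-CH=CH unit (C15=C15'). A 2-methylalk-1-enyl group is the retron of syn methylmetalation of a terminal alkyne (C13≡C14), so alkyne, methyl and haloalkene can be joined in one flask.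
Forward order: linchpins 2 (C2) and 5 (C4) are made. The ψ chain grows from 6-methylhept-5-en-2-one (C5' to C9' to C13' to C15), the ε chain grows from (R)-α-ionone (C9 to C14), and the halves are joined last. No ring is formed, because the cyclohexene ring comes with α-ionone.
Stereochemistry: C6 (R) comes from (R)-α-ionone and is never a reacting centre. The five trisubstituted E alkenes come from syn carboalumination. The disubstituted E alkenes come from α-ionone and from the E-haloalkene linchpins, with retention.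

Key step: step 12

Assumption: (R)-(+)-α-ionone 17 is taken as a purchasable chiral-pool compound of high enantiomeric purity, checked by chiral GC before use.
General remark: all polyenes are handled under argon, in dim light, without acid, and are used soon after preparation.

Step 1
Reactants: 1 acetylene
Product: 2 (E)-1-bromo-2-iodoethene
Conditions: IBr, 48% aq HBr, 0 °C, acetylene bubbled in
Reagents that add atoms: iodine monobromide, BrI
Why: Electrophilic anti addition of IBr to the alkyne through a bridged iodonium ion should give the E-dihaloethene (halogenation of an alkyne).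

Step 2
Reactants: 3 ethynyl(trimethyl)silane; 2 (E)-1-bromo-2-iodoethene
Product: 5 [(3E)-4-bromobut-3-en-1-yn-1-yl]trimethylsilane, via alkynylzinc bromide 4 (not isolated)
Conditions: 3, n-BuLi, THF, −78 °C; ZnBr2, 0 °C; then 2 (1.1 equiv), Pd(PPh3)4 (2 mol %), THF, 0 to 23 °C
Reagents that add atoms: none
Why: In this Negishi alkynyl–alkenyl coupling, zerovalent palladium inserts much faster into the carbon–iodine than into the carbon–bromine bond of 2, so one alkynyl group should be delivered with retention of the E geometry and the bromide kept for later use.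

Step 3
Reactants: 6 6-methylhept-5-en-2-one
Product: 8 6-methylhept-5-en-1-yne, via enol phosphate 7 (not isolated)
Conditions: LDA (1.05 equiv), THF, −78 °C; ClP(O)(OEt)2, −78 to 23 °C; then LDA (2.3 equiv), THF, −78 to 23 °C; H2O
Reagents that add atoms: none
Why: Kinetic deprotonation at the methyl group, O-phosphorylation and LDA-induced β-elimination of diethyl phosphate (methyl ketone to terminal alkyne conversion through the enol phosphate) should give the alkyne and leave the trisubstituted alkene alone.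

Step 4
Reactants: 8 6-methylhept-5-en-1-yne; 5 [(3E)-4-bromobut-3-en-1-yn-1-yl]trimethylsilane
Product: 10 trimethyl[(3E,5E)-6,10-dimethylundeca-3,5,9-trien-1-yn-1-yl]silane, via alkenylalane 9 (not isolated)
Conditions: Me3Al (2 equiv), Cp2ZrCl2 (25 mol %), ClCH2CH2Cl, 23 °C; volatiles removed in vacuo; then 5, ZnCl2 (0.3 equiv, co-catalyst), Pd2(dba)3 (2.5 mol %), P(2-furyl)3 (10 mol %), THF–DMF, 23 °C
Reagents that add atoms: trimethylaluminium, C[Al](C)C
Why: Zirconium-catalysed syn methylalumination of the terminal alkyne sets the E-trisubstituted C5'=C6' alkene, and the Negishi alkenyl–alkenyl coupling with 5 should proceed with retention at both sp2 carbons.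

Step 5
Reactants: 10 trimethyl[(3E,5E)-6,10-dimethylundeca-3,5,9-trien-1-yn-1-yl]silane
Product: 11 (3E,5E)-6,10-dimethylundeca-3,5,9-trien-1-yne
Conditions: K2CO3 (cat.), MeOH–THF, 23 °C
Reagents that add atoms: none
Why: Methoxide-mediated protodesilylation of an alkynylsilane is mild enough to leave the triene geometry untouched.

Step 6
Reactants: 11 (3E,5E)-6,10-dimethylundeca-3,5,9-trien-1-yne; 5 [(3E)-4-bromobut-3-en-1-yn-1-yl]trimethylsilane
Product: 13 trimethyl[(3E,5E,7E,9E)-6,10,14-trimethylpentadeca-3,5,7,9,13-pentaen-1-yn-1-yl]silane, via alkenylalane 12 (not isolated)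
Conditions: Me3Al (2 equiv), Cp2ZrCl2 (25 mol %), ClCH2CH2Cl, 23 °C; volatiles removed in vacuo; then 5, ZnCl2 (0.3 equiv, co-catalyst), Pd2(dba)3 (2.5 mol %), P(2-furyl)3 (10 mol %), THF–DMF, 23 °C
Reagents that add atoms: trimethylaluminium, C[Al](C)C
Why: The same zirconium-catalysed methylalumination/Negishi coupling, known to work on conjugated dienynes, sets the E C9'=C10' alkene by syn addition and brings in the E C11'=C12' unit with retention.

Step 7
Reactants: 13 trimethyl[(3E,5E,7E,9E)-6,10,14-trimethylpentadeca-3,5,7,9,13-pentaen-1-yn-1-yl]silane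
Product: 14 (3E,5E,7E,9E)-6,10,14-trimethylpentadeca-3,5,7,9,13-pentaen-1-yne
Conditions: K2CO3 (cat.), MeOH–THF, 23 °C
Reagents that add atoms: none
Why: Protodesilylation of the alkynylsilane under weakly basic methanolysis should free the terminal alkyne without isomerising the polyene.

Step 8
Reactants: 14 (3E,5E,7E,9E)-6,10,14-trimethylpentadeca-3,5,7,9,13-pentaen-1-yne; 2 (E)-1-bromo-2-iodoethene
Product: 16 (1E,3E,5E,7E,9E,11E)-1-bromo-4,8,12,16-tetramethylheptadeca-1,3,5,7,9,11,15-heptaene, via alkenylalane 15 (not isolated)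
Conditions: Me3Al (2 equiv), Cp2ZrCl2 (25 mol %), ClCH2CH2Cl, 23 °C; volatiles removed in vacuo; then 2 (1.3 equiv), ZnCl2 (0.3 equiv, co-catalyst), Pd(PPh3)4 (3 mol %), THF, 0 to 23 °C
Reagents that add atoms: trimethylaluminium, C[Al](C)C
Why: Syn methylalumination sets the E C13'=C14' alkene, and the Negishi coupling should take place only at the more reactive carbon–iodine bond of the excess linchpin 2, which leaves the E-bromodiene terminus (C15'=C15–Br) for the union.

Step 9
Reactants: 17 (R)-α-ionone, (3E)-4-[(1R)-2,6,6-trimethylcyclohex-2-en-1-yl]but-3-en-2-one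
Product: 19 (6R)-6-[(1E)-but-1-en-3-yn-1-yl]-1,5,5-trimethylcyclohex-1-ene, via enol phosphate 18 (not isolated)
Conditions: LDA (1.05 equiv), THF, −78 °C; ClP(O)(OEt)2, −78 to 0 °C; then LDA (2.3 equiv), THF, −78 to 0 °C; H2O
Reagents that add atoms: none
Why: Kinetic deprotonation by LDA at −78 °C should occur at the methyl group and not at the γ-position C6, so O-phosphorylation and LDA-induced β-elimination (methyl ketone to terminal alkyne conversion through the enol phosphate) should give 19 with C6 (R) and the E C7=C8 alkene unchanged.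

Step 10
Reactants: 19 (6R)-6-[(1E)-but-1-en-3-yn-1-yl]-1,5,5-trimethylcyclohex-1-ene; 5 [(3E)-4-bromobut-3-en-1-yn-1-yl]trimethylsilane
Product: 21 trimethyl{(3E,5E,7E)-6-methyl-8-[(1R)-2,6,6-trimethylcyclohex-2-en-1-yl]octa-3,5,7-trien-1-yn-1-yl}silane, via alkenylalane 20 (not isolated)
Conditions: Me3Al (2 equiv), Cp2ZrCl2 (25 mol %), ClCH2CH2Cl, 23 °C; volatiles removed in vacuo; then 5, ZnCl2 (0.3 equiv, co-catalyst), Pd2(dba)3 (2.5 mol %), P(2-furyl)3 (10 mol %), THF–DMF, 23 °C; cold aq NaHCO3 work-up
Reagents that add atoms: trimethylaluminium, C[Al](C)C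
Why: Zirconium-catalysed syn methylalumination sets the E C9=C10 alkene and installs C19, the Negishi coupling adds the E C11=C12 enyne unit with retention, and the aprotic medium leaves the doubly allylic C6–H alone.

Step 11
Reactants: 21 trimethyl{(3E,5E,7E)-6-methyl-8-[(1R)-2,6,6-trimethylcyclohex-2-en-1-yl]octa-3,5,7-trien-1-yn-1-yl}silane
Product: 22 (6R)-1,5,5-trimethyl-6-[(1E,3E,5E)-3-methylocta-1,3,5-trien-7-yn-1-yl]cyclohex-1-ene
Conditions: K2CO3 (cat.), MeOH–THF, 23 °C
Reagents that add atoms: none
Why: Protodesilylation with carbonate in methanol is far too weakly basic to deprotonate the hydrocarbon C6–H, so the alkyne should be freed without racemisation or migration of the ring alkene.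

Step 12
Reactants: 22 (6R)-1,5,5-trimethyl-6-[(1E,3E,5E)-3-methylocta-1,3,5-trien-7-yn-1-yl]cyclohex-1-ene; 16 (1E,3E,5E,7E,9E,11E)-1-bromo-4,8,12,16-tetramethylheptadeca-1,3,5,7,9,11,15-heptaene
Product: 24 (6R)-ε,ψ-carotene (δ-carotene), via alkenylalane 23 (not isolated)
Conditions: 22 (1.1 equiv), Me3Al (2 equiv), Cp2ZrCl2 (25 mol %), ClCH2CH2Cl, 23 °C; volatiles removed in vacuo; then 16, ZnCl2 (0.3 equiv, co-catalyst), Pd2(dba)3 (2.5 mol %), P(2-furyl)3 (10 mol %), THF–DMF, 23 °C, dark, argon; cold aq NaHCO3 work-up, crystallisation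
Reagents that add atoms: trimethylaluminium, C[Al](C)C
Why: Me3Al and Cp2ZrCl2 form a polarised methylzirconocene–alane pair that adds CH3 and metal in a syn four-centre fashion to the only alkyne of 22, with CH3 going to the internal C13 and the metal, after exchange to aluminium, to the terminal C14, which gives E-alkenylalane 23. Once the excess Me3Al is pumped off, ZnCl2 relays the alkenyl group from aluminium to the alkenylpalladium bromide formed by oxidative addition of zerovalent palladium into the C15–Br bond of 16, and reductive elimination forms C14–C15 with retention at both sp2 carbons. The closest known reaction type is the tandem zirconium-catalysed methylalumination/Negishi alkenyl–alkenyl coupling, which is established for conjugated polyenynes and bromopolyenes of the carotenoid and retinoid class. No ring is closed and no sp3 stereocentre is made: the E geometry of the new C13=C14 alkene is fixed by the syn addition, that of C15=C15' is carried over from 16, and C6 stays a spectator because the medium is aprotic and holds neither a strong base nor a Brønsted acid. The step needs chemoselectivity for the alkyne over the four alkenes of 22 (di- and trisubstituted alkenes are inert to methylalumination at 23 °C), regioselectivity (secured by the terminal position of the alkyne) and cross-coupling over methyl transfer or homocoupling (secured by removal of Me3Al and the fast zinc relay). In one operation three components (C18 + C1 + C21) are joined, C20 is installed and the all-E conjugated decaene is completed.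

**Compound list**
1 | acetylene | C#C | starting material
2 | (E)-1-bromo-2-iodoethene | Br/C=C/I | intermediate
3 | ethynyl(trimethyl)silane | C#C[Si](C)(C)C | starting material
4 | bromo[(trimethylsilyl)ethynyl]zinc | C[Si](C)(C)C#C[Zn]Br | intermediate
5 | [(3E)-4-bromobut-3-en-1-yn-1-yl]trimethylsilane | C[Si](C)(C)C#C/C=C/Br | intermediate
6 | 6-methylhept-5-en-2-one | CC(=O)CCC=C(C)C | starting material
7 | diethyl 6-methylhepta-1,5-dien-2-yl phosphate | C=C(CCC=C(C)C)OP(=O)(OCC)OCC | intermediate
8 | 6-methylhept-5-en-1-yne | C#CCCC=C(C)C | intermediate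
9 | [(1E)-2,6-dimethylhepta-1,5-dien-1-yl]dimethylaluminium | C[Al](C)/C=C(C)/CCC=C(C)C | intermediate
10 | trimethyl[(3E,5E)-6,10-dimethylundeca-3,5,9-trien-1-yn-1-yl]silane | CC(C)=CCC/C(C)=C/C=C/C#C[Si](C)(C)C | intermediate
11 | (3E,5E)-6,10-dimethylundeca-3,5,9-trien-1-yne | CC(C)=CCC/C(C)=C/C=C/C#C | intermediate
12 | dimethyl[(1E,3E,5E)-2,6,10-trimethylundeca-1,3,5,9-tetraen-1-yl]aluminium | CC(C)=CCC/C(C)=C/C=C/C(C)=C/[Al](C)C | intermediate
13 | trimethyl[(3E,5E,7E,9E)-6,10,14-trimethylpentadeca-3,5,7,9,13-pentaen-1-yn-1-yl]silane | CC(C)=CCC/C(C)=C/C=C/C(C)=C/C=C/C#C[Si](C)(C)C | intermediate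
14 | (3E,5E,7E,9E)-6,10,14-trimethylpentadeca-3,5,7,9,13-pentaen-1-yne | CC(C)=CCC/C(C)=C/C=C/C(C)=C/C=C/C#C | intermediate
15 | dimethyl[(1E,3E,5E,7E,9E)-2,6,10,14-tetramethylpentadeca-1,3,5,7,9,13-hexaen-1-yl]aluminium | CC(C)=CCC/C(C)=C/C=C/C(C)=C/C=C/C(C)=C/[Al](C)C | intermediate
16 | (1E,3E,5E,7E,9E,11E)-1-bromo-4,8,12,16-tetramethylheptadeca-1,3,5,7,9,11,15-heptaene | CC(C)=CCC/C(C)=C/C=C/C(C)=C/C=C/C(C)=C/C=C/Br | intermediate
17 | (R)-α-ionone, (3E)-4-[(1R)-2,6,6-trimethylcyclohex-2-en-1-yl]but-3-en-2-one | CC(=O)/C=C/[C@H]1C(C)=CCCC1(C)C | starting material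
18 | diethyl (3E)-4-[(1R)-2,6,6-trimethylcyclohex-2-en-1-yl]buta-1,3-dien-2-yl phosphate | C=C(OP(=O)(OCC)OCC)/C=C/[C@H]1C(C)=CCCC1(C)C | intermediate
19 | (6R)-6-[(1E)-but-1-en-3-yn-1-yl]-1,5,5-trimethylcyclohex-1-ene | C#C/C=C/[C@H]1C(C)=CCCC1(C)C | intermediate
20 | dimethyl{(1E,3E)-2-methyl-4-[(1R)-2,6,6-trimethylcyclohex-2-en-1-yl]buta-1,3-dien-1-yl}aluminium | C[Al](C)/C=C(C)/C=C/[C@H]1C(C)=CCCC1(C)C | intermediate
21 | trimethyl{(3E,5E,7E)-6-methyl-8-[(1R)-2,6,6-trimethylcyclohex-2-en-1-yl]octa-3,5,7-trien-1-yn-1-yl}silane | C[Si](C)(C)C#C/C=C/C=C(C)/C=C/[C@H]1C(C)=CCCC1(C)C | intermediate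
22 | (6R)-1,5,5-trimethyl-6-[(1E,3E,5E)-3-methylocta-1,3,5-trien-7-yn-1-yl]cyclohex-1-ene | C#C/C=C/C=C(C)/C=C/[C@H]1C(C)=CCCC1(C)C | intermediate
23 | {(1E,3E,5E,7E)-2,6-dimethyl-8-[(1R)-2,6,6-trimethylcyclohex-2-en-1-yl]octa-1,3,5,7-tetraen-1-yl}dimethylaluminium | C[Al](C)/C=C(C)/C=C/C=C(C)/C=C/[C@H]1C(C)=CCCC1(C)C | intermediate
24 | (6R)-ε,ψ-carotene (δ-carotene) | CC(C)=CCC/C(C)=C/C=C/C(C)=C/C=C/C(C)=C/C=C/C=C(C)/C=C/C=C(C)/C=C/[C@H]1C(C)=CCCC1(C)C | target

**Count**
Total steps: 12. Longest linear sequence: 8 steps (1, 2, 4, 5, 6, 7, 8, 12).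

**Steps most likely to fail**

Step 12. The Lewis-acid- and light-sensitive tetraenyne may be methylaluminated incompletely, a slow metal relay may let the polyene geometry drift, and homocoupling may compete. The fallback sets out from 22 and 14 and comes back at 24. It divides the one-flask event into two isolated, purifiable partners that are joined at the same bond by a Suzuki–Miyaura coupling.
- Alane 23, made from 22 as before, is quenched with I2 in THF at −30 °C. This gives the alkenyl iodide (6R)-6-[(1E,3E,5E,7E)-8-iodo-3,7-dimethylocta-1,3,5,7-tetraen-1-yl]-1,5,5-trimethylcyclohex-1-ene F1.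
- Alane 15, made from 14 as before, is converted with ZnCl2 (1 equiv) to the zinc reagent. It is then coupled with commercial (E)-2-bromovinylboronic acid MIDA ester (Pd2(dba)3, P(2-furyl)3, THF) to give the crystalline (1E,3E,5E,7E,9E,11E)-4,8,12,16-tetramethylheptadeca-1,3,5,7,9,11,15-heptaen-1-ylboronic acid MIDA ester F2.
- F1 and F2 are joined under slow-release conditions (Pd(OAc)2, SPhos, aq NaOH, THF, 23 °C, dark) to give 24.

Step 9. Competing γ-deprotonation at the doubly allylic C6 by LDA may erode the enantiomeric purity or move the ring alkene into conjugation. The fallback sets out from 17 and comes back at 21, so it replaces steps 9 and 10. It avoids amide bases on the ionone stage by building the chain through carbonyl olefinations.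
- A Horner–Wadsworth–Emmons reaction of 17 with triethyl phosphonoacetate (NaH, THF, 23 °C) and removal of the minor 9Z isomer gives ethyl (2E,4E)-3-methyl-5-[(1R)-2,6,6-trimethylcyclohex-2-en-1-yl]penta-2,4-dienoate F3.
- Reduction with i-Bu2AlH in CH2Cl2 at −78 °C gives (2E,4E)-3-methyl-5-[(1R)-2,6,6-trimethylcyclohex-2-en-1-yl]penta-2,4-dien-1-ol F4.
- Oxidation with MnO2 in CH2Cl2 gives (2E,4E)-3-methyl-5-[(1R)-2,6,6-trimethylcyclohex-2-en-1-yl]penta-2,4-dienal F5.
- A Wittig reaction of F5 with the ylide from [3-(trimethylsilyl)prop-2-yn-1-yl]triphenylphosphonium bromide (n-BuLi, THF, −78 to 0 °C) forms C11=C12. Chromatographic removal of the minor Z isomer then gives 21.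

Step 8. The first-formed bromodiene may react again at its carbon–bromine bond (double coupling to a symmetrical C40 polyene), and the bromoheptaene may decay during isolation. The fallback sets out from 14 and comes back at 24, with F8 taking the place of 16 in step 12. It builds the haloalkene terminus by carbonyl chemistry instead of a dihaloethene linchpin.
- Alane 15, made from 14 as before, is turned into its ate complex with n-BuLi and treated with paraformaldehyde in THF. This gives (2E,4E,6E,8E,10E)-3,7,11,15-tetramethylhexadeca-2,4,6,8,10,14-hexaen-1-ol F6.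
- Oxidation with MnO2 in CH2Cl2 gives (2E,4E,6E,8E,10E)-3,7,11,15-tetramethylhexadeca-2,4,6,8,10,14-hexaenal F7.
- A Takai olefination (CHI3, CrCl2, THF, 0 °C) gives (1E,3E,5E,7E,9E,11E)-1-iodo-4,8,12,16-tetramethylheptadeca-1,3,5,7,9,11,15-heptaene F8.

**Further compounds**
F1 | step 12 | (6R)-6-[(1E,3E,5E,7E)-8-iodo-3,7-dimethylocta-1,3,5,7-tetraen-1-yl]-1,5,5-trimethylcyclohex-1-ene | I/C=C(C)/C=C/C=C(C)/C=C/[C@H]1C(C)=CCCC1(C)C
F2 | step 12 | (1E,3E,5E,7E,9E,11E)-4,8,12,16-tetramethylheptadeca-1,3,5,7,9,11,15-heptaen-1-ylboronic acid MIDA ester | CC(C)=CCC/C(C)=C/C=C/C(C)=C/C=C/C(C)=C/C=C/B1OC(=O)CN(C)CC(=O)O1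
F3 | step 9 | ethyl (2E,4E)-3-methyl-5-[(1R)-2,6,6-trimethylcyclohex-2-en-1-yl]penta-2,4-dienoate | CCOC(=O)/C=C(C)/C=C/[C@H]1C(C)=CCCC1(C)C
F4 | step 9 | (2E,4E)-3-methyl-5-[(1R)-2,6,6-trimethylcyclohex-2-en-1-yl]penta-2,4-dien-1-ol | OC/C=C(C)/C=C/[C@H]1C(C)=CCCC1(C)C
F5 | step 9 | (2E,4E)-3-methyl-5-[(1R)-2,6,6-trimethylcyclohex-2-en-1-yl]penta-2,4-dienal | O=C/C=C(C)/C=C/[C@H]1C(C)=CCCC1(C)C
F6 | step 8 | (2E,4E,6E,8E,10E)-3,7,11,15-tetramethylhexadeca-2,4,6,8,10,14-hexaen-1-ol | CC(C)=CCC/C(C)=C/C=C/C(C)=C/C=C/C(C)=C/CO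
F7 | step 8 | (2E,4E,6E,8E,10E)-3,7,11,15-tetramethylhexadeca-2,4,6,8,10,14-hexaenal | CC(C)=CCC/C(C)=C/C=C/C(C)=C/C=C/C(C)=C/C=O
F8 | step 8 | (1E,3E,5E,7E,9E,11E)-1-iodo-4,8,12,16-tetramethylheptadeca-1,3,5,7,9,11,15-heptaene | CC(C)=CCC/C(C)=C/C=C/C(C)=C/C=C/C(C)=C/C=C/I
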